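**Retrosynthetic overview**
1. The 4,5-epoxide is the last ring: peripheral epoxidation of the (4Z)-olefin of the finished macrolactone.
2. Key disconnection C6–C7 plus O–C12: oxidation of an acyclic allylic alcohol releases a Z-enal that is trapped by a pendant 2-(methoxycarbonyl)allylboronate, then lactonises. The ten-membered carbocycle and the cis-fused α-methylene lactone form in that one operation.
3. The allylboronate arm comes from cross-metathesis of a C7 vinyl group; the C8 ester comes from (S)-2-methyloxirane-2-carboxylic acid.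
4. C8–C9 by reagent-controlled syn-alkoxyallylboration of a 2-formyl enoate; C1=C10 by Morita–Baylis–Hillman reaction of a neryl acetate-derived aldehyde, then SN2′ bromination and oxidation.
5. Ring order: side-chain oxirane (bought in) → carbocycle + lactone (same step) → ring epoxide.

Assumption: allyl methoxymethyl ether, (R)-2-methylglycidol, B2pin2 and (+)-Ipc2BOMe are taken as catalogue chemicals; locants C1–C15 are germacranolide locants (C6 carries the lactone oxygen, C7 is the ring-fusion carbon, C10 carries CO2Me).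

**Step 1**
Reactants: 1 neryl acetate
Product: 3 (2Z)-3-methyl-6-oxohex-2-en-1-yl acetate, via secondary ozonide 2 (not isolated)
Conditions: O3 (1.0 equiv, Sudan Red end-point), CH2Cl2, −78 °C; then Me2S, −78 → 23 °C
Reagents that add atoms: ozone, [O-][O+]=O
Why: Ozonolysis with reductive work-up; the 2,3-olefin is deactivated by the allylic acetate, so one equivalent of ozone cleaves only the isopropylidene end and no stereocentre is formed.

**Step 2**
Reactants: 3 (2Z)-3-methyl-6-oxohex-2-en-1-yl acetate; 4 methyl acrylate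
Product: 5 methyl (6Z)-8-(acetyloxy)-3-hydroxy-6-methyl-2-methylideneoct-6-enoate (racemic)
Conditions: DABCO (1,4-diazabicyclo[2.2.2]octane, 0.5 equiv), neat methyl acrylate (3 equiv), 23 °C, 5 d
Reagents that add atoms: none
Why: Morita–Baylis–Hillman reaction of an unhindered aliphatic aldehyde; the new carbinol centre is racemic but is erased in step 3.

**Step 3**
Reactants: 5 methyl (6Z)-8-(acetyloxy)-3-hydroxy-6-methyl-2-methylideneoct-6-enoate
Product: 7 methyl (2Z,6Z)-8-(acetyloxy)-2-(bromomethyl)-6-methylocta-2,6-dienoate, via alkoxysulfonium bromide 6 (not isolated)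
Conditions: NBS, Me2S, CH2Cl2, 0 → 23 °C
Reagents that add atoms: N-bromosuccinimide, O=C1CCC(=O)N1Br
Why: Corey–Kim-type activation of the allylic alcohol followed by SN2′ attack of bromide gives the conjugated (Z)-2-(bromomethyl)-2-enoate, which fixes the C1=C10 geometry of the target (the future C9 cis to C2, ester trans).

**Step 4**
Reactants: 7 methyl (2Z,6Z)-8-(acetyloxy)-2-(bromomethyl)-6-methylocta-2,6-dienoate
Product: 9 methyl (2E,6Z)-8-(acetyloxy)-2-formyl-6-methylocta-2,6-dienoate, via N-alkoxymorpholinium bromide 8 (not isolated)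
Conditions: NMO (4 equiv), 4 Å MS, MeCN, 23 °C; used crude at once
Reagents that add atoms: 4-methylmorpholine N-oxide, C[N+]1([O-])CCOCC1
Why: Ganem (Kornblum-type) oxidation: the N-oxide displaces the allylic bromide and base-induced elimination gives the aldehyde with the trisubstituted olefin geometry unchanged.

**Step 5**
Reactants: 9 methyl (2E,6Z)-8-(acetyloxy)-2-formyl-6-methylocta-2,6-dienoate; 10 allyl methoxymethyl ether
Product: 14 methyl (2E,6Z)-8-(acetyloxy)-2-[(1S,2S)-1-hydroxy-2-(methoxymethoxy)but-3-en-1-yl]-6-methylocta-2,6-dienoate, via allyllithium 11 (not isolated), via allylborane 12 (not isolated), via borinate 13 (not isolated)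
Conditions: 10, s-BuLi, THF, −78 °C; (+)-Ipc2BOMe (from (−)-α-pinene); BF3·OEt2; then 9, −78 °C; HOCH2CH2NH2, Et2O, 23 °C
Reagents that add atoms: none
Why: Brown (Z)-γ-alkoxyallylboration: the chair transition state of the (Z)-allylborane gives the syn diol monoether, and the isopinocampheyl groups from (−)-α-pinene select the aldehyde face that gives (8S,9S) by reagent control.

**Step 6**
Reactants: 14 methyl (2E,6Z)-8-(acetyloxy)-2-[(1S,2S)-1-hydroxy-2-(methoxymethoxy)but-3-en-1-yl]-6-methylocta-2,6-dienoate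
Product: 15 methyl (2E,6Z)-8-(acetyloxy)-2-[(1S,2S)-1-(acetyloxy)-2-(methoxymethoxy)but-3-en-1-yl]-6-methylocta-2,6-dienoate
Conditions: Ac2O, pyridine, DMAP (cat.), CH2Cl2, 0 → 23 °C
Reagents that add atoms: acetic anhydride, CC(=O)OC(C)=O
Why: DMAP-catalysed acylation of the only free hydroxyl (C9); no stereocentre is touched.

**Step 7**
Reactants: 15 methyl (2E,6Z)-8-(acetyloxy)-2-[(1S,2S)-1-(acetyloxy)-2-(methoxymethoxy)but-3-en-1-yl]-6-methylocta-2,6-dienoate
Product: 16 methyl (2E,6Z)-8-(acetyloxy)-2-[(1S,2S)-1-(acetyloxy)-2-hydroxybut-3-en-1-yl]-6-methylocta-2,6-dienoate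
Conditions: ZnBr2 (1 equiv), n-PrSH (2 equiv), CH2Cl2, 0 °C, 10 min
Reagents that add atoms: none
Why: Lewis acid/thiol transacetalisation removes the MOM ether in minutes at 0 °C and leaves acetates and olefins alone; no stereocentre is touched.

**Step 8**
Reactants: 17 methyl 2-(bromomethyl)prop-2-enoate
Product: 18 methyl 2-[(4,4,5,5-tetramethyl-1,3,2-dioxaborolan-2-yl)methyl]prop-2-enoate
Conditions: B2pin2, CuI (10 mol %), PPh3 (13 mol %), LiOMe, DMF, 23 °C
Reagents that add atoms: bis(pinacolato)diboron, CC1(C)OB(OC1(C)C)B1OC(C)(C)C(C)(C)O1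
Why: Copper-catalysed borylation of an allylic bromide (boryl-copper addition then β-bromide elimination, formally SN2′ and degenerate here).

**Step 9**
Reactants: 16 methyl (2E,6Z)-8-(acetyloxy)-2-[(1S,2S)-1-(acetyloxy)-2-hydroxybut-3-en-1-yl]-6-methylocta-2,6-dienoate; 18 methyl 2-[(4,4,5,5-tetramethyl-1,3,2-dioxaborolan-2-yl)methyl]prop-2-enoate
Product: 19 dimethyl (2E,4S,5S,6E)-5-(acetyloxy)-6-[(4Z)-6-(acetyloxy)-4-methylhex-4-en-1-ylidene]-4-hydroxy-2-[(4,4,5,5-tetramethyl-1,3,2-dioxaborolan-2-yl)methyl]hept-2-enedioate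
Conditions: 18 (4 equiv), RuCl2(H2IMes)(=CH-C6H4-2-OiPr) (second-generation Hoveyda–Grubbs catalyst, 10 mol %), CH2Cl2, 40 °C
Reagents that add atoms: none
Why: Olefin cross-metathesis of the terminal vinyl group (free allylic hydroxyl) with an excess of the 1,1-disubstituted acrylate; the trisubstituted olefin forms under thermodynamic control with the ester trans to C8 (CH2Bpin cis to C8), and the other olefins are trisubstituted or electron-poor and do not react.

**Step 10**
Reactants: 20 (R)-2-methylglycidol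
Product: 21 (2S)-2-methyloxirane-2-carboxylic acid
Conditions: RuCl3·xH2O (2 mol %), NaIO4, MeCN/EtOAc/H2O, 0 → 23 °C
Reagents that add atoms: sodium periodate, [Na+].[O-]I(=O)(=O)=O; water, O
Why: RuO4 oxidation (Sharpless RuCl3/NaIO4 conditions) of a primary epoxy alcohol to the glycidic acid; the quaternary centre is not involved (the descriptor changes from R to S only because the CIP priorities change).

**Step 11**
Reactants: 19 dimethyl (2E,4S,5S,6E)-5-(acetyloxy)-6-[(4Z)-6-(acetyloxy)-4-methylhex-4-en-1-ylidene]-4-hydroxy-2-[(pinacolboryl)methyl]hept-2-enedioate; 21 (2S)-2-methyloxirane-2-carboxylic acid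
Product: 23 dimethyl (2E,4S,5S,6E)-5-(acetyloxy)-6-[(4Z)-6-(acetyloxy)-4-methylhex-4-en-1-ylidene]-4-{[(2S)-2-methyloxirane-2-carbonyl]oxy}-2-[(4,4,5,5-tetramethyl-1,3,2-dioxaborolan-2-yl)methyl]hept-2-enedioate, via mixed anhydride 22 (not isolated)
Conditions: 21, 2,4,6-trichlorobenzoyl chloride, Et3N, THF, 0 °C; then 19, DMAP, toluene, 0 → 23 °C
Reagents that add atoms: none
Why: Yamaguchi esterification through the mixed anhydride acylates the hindered secondary C8 alcohol; it is run cold and at once so the neighbouring acetate does not migrate, and no stereocentre is touched.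

**Step 12**
Reactants: 23 the C8 epoxy ester from step 11
Product: 24 dimethyl (2E,4S,5S,6E)-5-(acetyloxy)-6-[(4Z)-6-hydroxy-4-methylhex-4-en-1-ylidene]-4-{[(2S)-2-methyloxirane-2-carbonyl]oxy}-2-[(4,4,5,5-tetramethyl-1,3,2-dioxaborolan-2-yl)methyl]hept-2-enedioate
Conditions: Novozym 435 (immobilised Candida antarctica lipase B), n-BuOH (5 equiv), MTBE, 30 °C
Reagents that add atoms: none
Why: Lipase-catalysed transesterification is selective for the unhindered primary allylic acetate over the hindered secondary acetate, the methyl esters and the glycidic ester.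

**Step 13 (key step)**
Reactants: 24 the C6 allylic alcohol from step 12
Product: 27 methyl (3aS,4S,5S,6E,10Z,11aS)-5-(acetyloxy)-10-methyl-3-methylidene-4-{[(2S)-2-methyloxirane-2-carbonyl]oxy}-2-oxo-2,3,3a,4,5,8,9,11a-octahydrocyclodeca[b]furan-6-carboxylate, via enal 25 (not isolated), via cyclised borate 26 (not isolated)
Conditions: activated MnO2 (20 equiv), CH2Cl2 (3 mM), 40 °C, 16 h; then p-TsOH·H2O (0.1 equiv), 23 °C, same flask
Reagents that add atoms: none
Why: Proposed new method: MnO2 oxidises only the allylic C6 alcohol, and the Z-enal is trapped by the pendant allylboronate through a six-membered chair transition state (closest known reactions: additions of 2-alkoxycarbonyl allylboronates to aldehydes that give α-methylene-γ-butyrolactones, and in situ trapping of MnO2-generated aldehydes); C8, cis to CH2B, sits axial so C6–O and C7–C8 come out syn (cis-fused lactone), attack anti to the C8–C9 bond with C8–H eclipsing the enoate (1,3-allylic strain) sets C7 relative to C8, and the borate then acylates itself on the neighbouring ester, so carbocycle and lactone form in one operation.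

**Step 14**
Reactants: 27 the macrolactone from step 13
Product: 28 target CNP0274195.1 [(4R,5S)-4,5-epoxide of 27; germacranolide locants 4R,5S,6R,7R,8S,9S; side chain 2S]
Conditions: mCPBA (1.1 equiv), NaHCO3, CH2Cl2, 0 °C
Reagents that add atoms: 3-chloroperoxybenzoic acid, OOC(=O)c1cccc(Cl)c1
Why: Prilezhaev epoxidation of the only electron-rich olefin (enoate, α-methylene lactone and epoxy ester are inert); with H6 eclipsing C3 (1,3-allylic strain) the C6–C7 ring bond shields the inner face, so the peracid adds from the outer face that carries the lactone oxygen and gives the (4R,5S)-epoxide syn to C6–O.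

**Compound list**
1 | neryl acetate, (2Z)-3,7-dimethylocta-2,6-dien-1-yl acetate | CC(C)=CCC/C(C)=C\COC(C)=O | starting material
2 | secondary ozonide, (2Z)-5-(5,5-dimethyl-1,2,4-trioxolan-3-yl)-3-methylpent-2-en-1-yl acetate | CC1(C)OOC(CC/C(C)=C\COC(C)=O)O1 | intermediate
3 | (2Z)-3-methyl-6-oxohex-2-en-1-yl acetate | O=CCC/C(C)=C\COC(C)=O | intermediate
4 | methyl acrylate | C=CC(=O)OC | starting material
5 | methyl (6Z)-8-(acetyloxy)-3-hydroxy-6-methyl-2-methylideneoct-6-enoate (racemic) | C=C(C(=O)OC)C(O)CC/C(C)=C\COC(C)=O | intermediate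
6 | alkoxy(dimethyl)sulfonium bromide of 5 (O–S bond at the carbinol oxygen) | C=C(C(=O)OC)C(O[S+](C)C)CC/C(C)=C\COC(C)=O.[Br-] | intermediate
7 | methyl (2Z,6Z)-8-(acetyloxy)-2-(bromomethyl)-6-methylocta-2,6-dienoate | BrC/C(C(=O)OC)=C\CC/C(C)=C\COC(C)=O | intermediate
8 | 4-alkoxy-4-methylmorpholin-4-ium bromide from 7 (O-alkylated NMO, bromide of 7 replaced by O–N) | C[N+]1(OC/C(C(=O)OC)=C\CC/C(C)=C\COC(C)=O)CCOCC1.[Br-] | intermediate
9 | methyl (2E,6Z)-8-(acetyloxy)-2-formyl-6-methylocta-2,6-dienoate | O=C/C(C(=O)OC)=C\CC/C(C)=C\COC(C)=O | intermediate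
10 | allyl methoxymethyl ether, 3-(methoxymethoxy)prop-1-ene | C=CCOCOC | starting material
11 | [(2Z)-3-(methoxymethoxy)prop-2-en-1-yl]lithium | [Li]C/C=C\OCOC | intermediate
12 | [(2Z)-3-(methoxymethoxy)prop-2-en-1-yl]bis(isopinocampheyl)borane, Ipc from (−)-α-pinene | COCO/C=C\CB([C@H]1C[C@H]2C[C@H](C2(C)C)[C@@H]1C)[C@H]1C[C@H]2C[C@H](C2(C)C)[C@@H]1C | intermediate
13 | bis(isopinocampheyl)borinate ester of 14 (B–O at C9) | C=C[C@H](OCOC)[C@@H](OB([C@H]1C[C@H]2C[C@H](C2(C)C)[C@@H]1C)[C@H]1C[C@H]2C[C@H](C2(C)C)[C@@H]1C)/C(C(=O)OC)=C\CC/C(C)=C\COC(C)=O | intermediate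
14 | methyl (2E,6Z)-8-(acetyloxy)-2-[(1S,2S)-1-hydroxy-2-(methoxymethoxy)but-3-en-1-yl]-6-methylocta-2,6-dienoate | C=C[C@H](OCOC)[C@@H](O)/C(C(=O)OC)=C\CC/C(C)=C\COC(C)=O | intermediate
15 | methyl (2E,6Z)-8-(acetyloxy)-2-[(1S,2S)-1-(acetyloxy)-2-(methoxymethoxy)but-3-en-1-yl]-6-methylocta-2,6-dienoate | C=C[C@H](OCOC)[C@@H](OC(C)=O)/C(C(=O)OC)=C\CC/C(C)=C\COC(C)=O | intermediate
16 | methyl (2E,6Z)-8-(acetyloxy)-2-[(1S,2S)-1-(acetyloxy)-2-hydroxybut-3-en-1-yl]-6-methylocta-2,6-dienoate | C=C[C@H](O)[C@@H](OC(C)=O)/C(C(=O)OC)=C\CC/C(C)=C\COC(C)=O | intermediate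
17 | methyl 2-(bromomethyl)prop-2-enoate | C=C(CBr)C(=O)OC | starting material
18 | methyl 2-[(4,4,5,5-tetramethyl-1,3,2-dioxaborolan-2-yl)methyl]prop-2-enoate | C=C(CB1OC(C)(C)C(C)(C)O1)C(=O)OC | intermediate
19 | dimethyl (2E,4S,5S,6E)-5-(acetyloxy)-6-[(4Z)-6-(acetyloxy)-4-methylhex-4-en-1-ylidene]-4-hydroxy-2-[(4,4,5,5-tetramethyl-1,3,2-dioxaborolan-2-yl)methyl]hept-2-enedioate | CC1(C)OB(OC1(C)C)C\C(C(=O)OC)=C/[C@H](O)[C@@H](OC(C)=O)/C(C(=O)OC)=C\CC/C(C)=C\COC(C)=O | intermediate
20 | (R)-2-methylglycidol, [(2R)-2-methyloxiran-2-yl]methanol | OC[C@]1(C)CO1 | starting material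
21 | (2S)-2-methyloxirane-2-carboxylic acid | OC(=O)[C@]1(C)CO1 | intermediate
22 | (2S)-2-methyloxirane-2-carboxylic 2,4,6-trichlorobenzoic anhydride | O=C(OC(=O)[C@]1(C)CO1)c1c(Cl)cc(Cl)cc1Cl | intermediate
23 | dimethyl (2E,4S,5S,6E)-5-(acetyloxy)-6-[(4Z)-6-(acetyloxy)-4-methylhex-4-en-1-ylidene]-4-{[(2S)-2-methyloxirane-2-carbonyl]oxy}-2-[(4,4,5,5-tetramethyl-1,3,2-dioxaborolan-2-yl)methyl]hept-2-enedioate | CC1(C)OB(OC1(C)C)C\C(C(=O)OC)=C/[C@H](OC(=O)[C@]2(C)CO2)[C@@H](OC(C)=O)/C(C(=O)OC)=C\CC/C(C)=C\COC(C)=O | intermediate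
24 | as 23 but with the primary acetate cleaved: 6-[(4Z)-6-hydroxy-4-methylhex-4-en-1-ylidene] | CC1(C)OB(OC1(C)C)C\C(C(=O)OC)=C/[C@H](OC(=O)[C@]2(C)CO2)[C@@H](OC(C)=O)/C(C(=O)OC)=C\CC/C(C)=C\CO | intermediate
25 | Z-enal from 24: 6-[(4Z)-4-methyl-6-oxohex-4-en-1-ylidene] | CC1(C)OB(OC1(C)C)C\C(C(=O)OC)=C/[C@H](OC(=O)[C@]2(C)CO2)[C@@H](OC(C)=O)/C(C(=O)OC)=C\CC/C(C)=C\C=O | intermediate
26 | cyclised pinacol borate: ten-membered carbocycle of 27 with C6–O–Bpin and C7 bearing 1-(methoxycarbonyl)ethenyl, lactone not yet closed, configurations as in 27 | CC1(C)OB(OC1(C)C)O[C@@H](\C=C(C)/C2)[C@H](C(=C)C(=O)OC)[C@H](OC(=O)[C@]1(C)CO1)[C@@H](OC(C)=O)/C(C(=O)OC)=C\C2 | intermediate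
27 | methyl (3aS,4S,5S,6E,10Z,11aS)-5-(acetyloxy)-10-methyl-3-methylidene-4-{[(2S)-2-methyloxirane-2-carbonyl]oxy}-2-oxo-2,3,3a,4,5,8,9,11a-octahydrocyclodeca[b]furan-6-carboxylate | C=C1C(=O)O[C@@H](\C=C(C)/C2)[C@H]1[C@H](OC(=O)[C@]1(C)CO1)[C@@H](OC(C)=O)/C(C(=O)OC)=C\C2 | intermediate
28 | CNP0274195.1, the (4R,5S)-4,5-epoxide of 27 (germacranolide locants 4R,5S,6R,7R,8S,9S; side chain 2S) | C=C1C(=O)O[C@@H]2[C@H]1[C@H](OC(=O)[C@]1(C)CO1)[C@@H](OC(C)=O)/C(C(=O)OC)=C\CC[C@@]1(C)O[C@@H]21 | target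

**Step count and weak points**
Total steps: 14. Longest linear sequence: 12 (steps 1–7, 9, 11, 12, 13, 14 from neryl acetate); steps 8 and 10 make the two side reagents.

Most likely to fail, first: step 13. The ten-membered ring may not close, or the allylboration may give the wrong C6/C7 relationship. The fallback is a zinc Barbier closure, which does not depend on the allyl geometry. It sets out from 16: Yamaguchi esterification with 21 (through 22) gives vinyl ester F1; cross-metathesis of F1 with 17 gives allylic bromide F2; the lipase removes the primary acetate to give allylic alcohol F3; MnO2 gives enal F4; slow addition of F4 to activated Zn dust in THF (40 °C, 2 mM, then aqueous NH4Cl) forms the C6–C7 bond and the zinc alkoxide lactonises, which returns the route at 27.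

Second: step 9. Cross-metathesis between a branched allylic alcohol olefin and a 1,1-disubstituted acrylate may stall or give the wrong olefin geometry. The fallback is a boron-tethered ring-closing metathesis, setting out from 16 and 18: NaIO4/NH4OAc cleaves the pinacol ester of 18 to boronic acid F5; condensation of F5 with the C8 hydroxyl of 16 (MgSO4, CH2Cl2) gives mixed boronic ester F6; RuCl2(H2IMes)(PCy3)(=CHPh) (second-generation Grubbs catalyst) closes the six-membered cyclic allylboronate F7, in which the ring fixes C8 cis to CH2B; exchange with pinacol opens the B–O bond and returns the route at 19.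

Third: step 14. The facial selectivity of the late epoxidation rests on a conformational argument. The fallback is a hydroxyl-directed epoxidation before the lactone is closed, setting out from 24: the MnO2 oxidation/allylboration is run without acid and borate 26 is hydrolysed (aqueous NaHCO3, cold) to hydroxy ester F8; VO(acac)2/t-BuOOH delivers oxygen syn to the C6 hydroxyl of this Z-allylic alcohol (threo, 1,3-allylic strain) to give epoxy alcohol F9; p-TsOH then closes the lactone and returns the route at 28.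

**Further compounds**
F1 | step 13 | vinyl ester: 16 acylated at C8–OH with (2S)-2-methyloxirane-2-carboxylic acid | C=C[C@H](OC(=O)[C@]1(C)CO1)[C@@H](OC(C)=O)/C(C(=O)OC)=C\CC/C(C)=C\COC(C)=O
F2 | step 13 | allylic bromide: bromine analogue of 23 (CH2Br in place of CH2Bpin, CH2Br cis to C8) | BrC\C(C(=O)OC)=C/[C@H](OC(=O)[C@]1(C)CO1)[C@@H](OC(C)=O)/C(C(=O)OC)=C\CC/C(C)=C\COC(C)=O
F3 | step 13 | allylic alcohol: F2 with the primary acetate cleaved | BrC\C(C(=O)OC)=C/[C@H](OC(=O)[C@]1(C)CO1)[C@@H](OC(C)=O)/C(C(=O)OC)=C\CC/C(C)=C\CO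
F4 | step 13 | enal: Z-enal from F3 | BrC\C(C(=O)OC)=C/[C@H](OC(=O)[C@]1(C)CO1)[C@@H](OC(C)=O)/C(C(=O)OC)=C\CC/C(C)=C\C=O
F5 | step 9 | boronic acid: [2-(methoxycarbonyl)prop-2-en-1-yl]boronic acid | OB(O)CC(=C)C(=O)OC
F6 | step 9 | mixed boronic ester of F5 with the C8 hydroxyl of 16 | C=C[C@H](OB(O)CC(=C)C(=O)OC)[C@@H](OC(C)=O)/C(C(=O)OC)=C\CC/C(C)=C\COC(C)=O
F7 | step 9 | cyclic allylboronate: 2-hydroxy-3,6-dihydro-2H-1,2-oxaborinine with CO2Me at C4 and the C9–C6 chain of 16 at C6 | OB1CC(C(=O)OC)=C[C@H](O1)[C@@H](OC(C)=O)/C(C(=O)OC)=C\CC/C(C)=C\COC(C)=O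
F8 | step 14 | hydroxy ester: ring-closed C6 alcohol (26 without boron), lactone open | O[C@@H](\C=C(C)/C1)[C@H](C(=C)C(=O)OC)[C@H](OC(=O)[C@]2(C)CO2)[C@@H](OC(C)=O)/C(C(=O)OC)=C\C1
F9 | step 14 | epoxy alcohol: (4R,5S)-4,5-epoxide of F8, epoxide oxygen syn to C6–OH | O[C@@H]2[C@H](C(=C)C(=O)OC)[C@H](OC(=O)[C@]1(C)CO1)[C@@H](OC(C)=O)/C(C(=O)OC)=C\CC[C@@]1(C)O[C@@H]21
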